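## Retrosynthetic overview

1. Target 31 ⇐ ketoreductase reduction of the C2 ketone of dione 30 (sets C2) ⇐ desilylation of 29.
2. 29 ⇐ intramolecular enolate C‑acylation (C1–C2 bond) of the dioxanone Weinreb amide 27, which closes the three‑carbon bridge and fixes C1.
3. 27 ⇐ C3‑alkylation of dioxanone 15 with the Z‑iodide 22 (from a Still–Gennari olefination), then adjustment of the C6 side chain to the amide.
4. 15 ⇐ sec/tert‑diol 12 + bromoacetic acid; 12 ⇐ hydroxy γ‑lactone 10 ⇐ inversion‑opening of the epoxide from Sharpless epoxidation of the nerol‑derived E‑allylic alcohol 3 (sets C9 and C5).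
5. Ring order: temporary γ‑lactone → 1,4‑dioxan‑2‑one → bridging ring (oxepane and seven‑membered lactone formed together) last.

Assumption: conjugate‑base salts (enolates, alkoxides, carboxylates) of numbered compounds are not numbered separately; TBS = tert‑butyldimethylsilyl, TBDPS = tert‑butyldiphenylsilyl; C1, C2, C5, C9 refer to the bicyclic numbering of the target.

## Route

Step 1
Reactants: 1 nerol [(2Z)-3,7-dimethylocta-2,6-dien-1-ol]
Product: 2 tert-butyl{[(2Z)-3,7-dimethylocta-2,6-dien-1-yl]oxy}diphenylsilane (neryl TBDPS ether)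
Conditions: TBDPSCl, imidazole, DMF, 0 °C → rt
Reagents that add atoms: tert-butyl(chloro)diphenylsilane, CC(C)(C)[Si](Cl)(c1ccccc1)c1ccccc1
Why: Silyl ether formation (substitution at silicon) masks the primary allylic hydroxyl with a robust group and deactivates the adjacent 2,3‑alkene towards the oxidations that follow.

Step 2
Reactants: 2 neryl TBDPS ether
Product: 3 (2E,6Z)-8-(TBDPS-oxy)-2,6-dimethylocta-2,6-dien-1-ol
Conditions: SeO2 (0.2 equiv), t-BuOOH (70% aq, 3 equiv), salicylic acid (0.1 equiv), CH2Cl2, rt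
Reagents that add atoms: tert-butyl hydroperoxide, CC(C)(C)OO
Why: Riley allylic oxidation (ene reaction then [2,3]-shift) occurs at the E‑methyl of the more electron‑rich distal trisubstituted alkene and gives the E‑allylic alcohol needed for directed epoxidation.

Step 3
Reactants: 3 E‑allylic alcohol
Product: 4 [(2S,3S)-3-[(3Z)-5-(TBDPS-oxy)-3-methylpent-3-en-1-yl]-2-methyloxiran-2-yl]methanol
Conditions: Ti(OiPr)4 (10 mol %), L-(+)-diethyl tartrate (12 mol %), t-BuOOH (anhydrous), 4 Å MS, CH2Cl2, –20 °C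
Reagents that add atoms: tert-butyl hydroperoxide, CC(C)(C)OO
Why: Sharpless–Katsuki asymmetric epoxidation with the catalytic Ti/L‑(+)‑tartrate complex delivers oxygen to one face of the only alkene carrying a free allylic OH (same sense as geraniol → 2S,3S), setting the future C9 (S) and the epoxide carbon that becomes C5.

Step 4
Reactants: 4 epoxy alcohol
Product: 5 (2R,3S)-3-[(3Z)-5-(TBDPS-oxy)-3-methylpent-3-en-1-yl]-2-methyloxirane-2-carbaldehyde
Conditions: TEMPO (0.1 equiv), PhI(OAc)2 (1.1 equiv), CH2Cl2, rt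
Reagents that add atoms: none
Why: TEMPO/oxoammonium oxidation converts the primary alcohol into the aldehyde without touching the epoxide or alkene, and the α‑carbon is quaternary so it cannot epimerise.

Step 5
Reactants: 5 epoxy aldehyde; 6 methyl (triphenyl-λ5-phosphanylidene)acetate
Product: 7 methyl (2E)-3-[(2S,3S)-3-[(3Z)-5-(TBDPS-oxy)-3-methylpent-3-en-1-yl]-2-methyloxiran-2-yl]prop-2-enoate
Conditions: CH2Cl2, rt
Reagents that add atoms: none
Why: Wittig olefination with a stabilised ylide adds the two carbons that become C3 and C2 under neutral conditions that leave the epoxide intact.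

Step 6
Reactants: 7 epoxy enoate
Product: 8 methyl 3-[(2S,3S)-3-[(3Z)-5-(TBDPS-oxy)-3-methylpent-3-en-1-yl]-2-methyloxiran-2-yl]propanoate
Conditions: 2-nitrobenzenesulfonohydrazide (excess), Et3N, CH2Cl2, rt
Reagents that add atoms: none
Why: Diimide reduction saturates the disubstituted conjugated alkene by concerted syn hydrogen transfer, while the trisubstituted alkene and the epoxide do not react.

Step 7
Reactants: 8 epoxy ester
Product: 10 (5R)-5-[(1S,4Z)-6-(TBDPS-oxy)-1-hydroxy-4-methylhex-4-en-1-yl]-5-methyloxolan-2-one, via epoxy acid 9 (not isolated)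
Conditions: LiOH, THF/MeOH/H2O, rt; aq HCl to pH 3; then CSA (5 mol %), CH2Cl2, 0 °C → rt
Reagents that add atoms: lithium hydroxide, [Li+].[OH-]
Why: Saponification followed by acid‑catalysed epoxy‑acid lactonisation, a 5‑exo opening by the carboxyl group at the tertiary epoxide carbon with inversion, gives the future C5 as R while C9 keeps its S configuration.

Step 8
Reactants: 10 hydroxy γ‑lactone
Product: 11 (4R,5S,8Z)-10-(TBDPS-oxy)-4,8-dimethyldec-8-ene-1,4,5-triol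
Conditions: LiAlH4, THF, 0 °C
Reagents that add atoms: none
Why: Hydride reduction of the lactone releases the tertiary alcohol and a primary alcohol without affecting either stereocentre.

Step 9
Reactants: 11 triol
Product: 12 (4R,5S,8Z)-1-(TBS-oxy)-10-(TBDPS-oxy)-4,8-dimethyldec-8-ene-4,5-diol
Conditions: TBSCl (1.05 equiv), imidazole, CH2Cl2, –20 → 0 °C
Reagents that add atoms: tert-butyl(chloro)dimethylsilane, CC(C)(C)[Si](C)(C)Cl
Why: Silylation is selective for the unhindered primary hydroxyl over the secondary and tertiary ones, leaving the 1,2‑diol free.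

Step 10
Reactants: 12 diol; 13 bromoacetic acid
Product: 15 (5S,6R)-6-[3-(TBS-oxy)propyl]-5-[(3Z)-5-(TBDPS-oxy)-3-methylpent-3-en-1-yl]-6-methyl-1,4-dioxan-2-one, via hydroxy acid 14 (not isolated)
Conditions: NaH (3.5 equiv), THF, 0 → 50 °C; aq HCl work-up (pH 3); then EDCI·HCl, DMAP (cat.), CH2Cl2, rt
Reagents that add atoms: none
Why: Williamson etherification of the less hindered secondary alkoxide with bromoacetate (a carboxylate cannot transacylate), then Steglich‑type lactonisation onto the tertiary hydroxyl, builds the dioxanone with the ether on C5 and the ester on C6 of that ring.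

Step 11
Reactants: 16 3-(TBS-oxy)propanal; 17 methyl 2-[bis(2,2,2-trifluoroethoxy)phosphoryl]propanoate
Product: 18 methyl (2Z)-5-(TBS-oxy)-2-methylpent-2-enoate
Conditions: KHMDS, 18-crown-6, THF, –78 °C
Reagents that add atoms: none
Why: Still–Gennari olefination gives the Z‑trisubstituted enoate under kinetic control, placing the ester carbon cis to the chain as required for the C1 side chain.

Step 12
Reactants: 18 Z‑enoate
Product: 19 (2Z)-5-(TBS-oxy)-2-methylpent-2-en-1-ol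
Conditions: DIBAL-H (2.5 equiv), CH2Cl2, –78 °C; Rochelle salt work-up
Reagents that add atoms: none
Why: 1,2‑Reduction of the enoate by the aluminium hydride gives the allylic alcohol with the Z geometry retained.

Step 13
Reactants: 19 Z‑allylic alcohol
Product: 20 (2Z)-1-(TBDPS-oxy)-5-(TBS-oxy)-2-methylpent-2-ene
Conditions: TBDPSCl, imidazole, CH2Cl2, rt
Reagents that add atoms: tert-butyl(chloro)diphenylsilane, CC(C)(C)[Si](Cl)(c1ccccc1)c1ccccc1
Why: Silyl ether formation gives the allylic oxygen the same robust TBDPS group as the other side chain.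

Step 14
Reactants: 20 bis‑silyl ether
Product: 21 (3Z)-5-(TBDPS-oxy)-4-methylpent-3-en-1-ol
Conditions: PPTS (0.3 equiv), EtOH, rt → 40 °C
Reagents that add atoms: none
Why: Mild acid‑catalysed solvolysis cleaves the primary TBS ether far faster than the TBDPS ether.

Step 15
Reactants: 21 homoallylic alcohol
Product: 22 tert-butyl{[(2Z)-5-iodo-2-methylpent-2-en-1-yl]oxy}diphenylsilane
Conditions: I2, PPh3, imidazole, CH2Cl2, 0 °C → rt
Reagents that add atoms: iodine, II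
Why: Appel‑type iodination converts the primary alcohol into the iodide by SN2 displacement of the oxyphosphonium group.

Step 16
Reactants: 15 dioxanone; 22 Z‑homoallylic iodide
Product: 23 (3RS,5S,6R)-3-[(3Z)-5-(TBDPS-oxy)-4-methylpent-3-en-1-yl]-5-[(3Z)-5-(TBDPS-oxy)-3-methylpent-3-en-1-yl]-6-[3-(TBS-oxy)propyl]-6-methyl-1,4-dioxan-2-one
Conditions: LiHMDS (1.1 equiv), THF, –78 °C; then HMPA, 22 (1.5 equiv), –78 → –30 °C
Reagents that add atoms: none
Why: SN2 alkylation of the lithium lactone enolate by the primary iodide installs the complete Z side chain, and the new C3 centre is left as an epimer mixture because it is re‑enolised in step 20.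

Step 17
Reactants: 23 alkylated dioxanone
Product: 24 (3RS,5S,6R)-3-[(3Z)-5-(TBDPS-oxy)-4-methylpent-3-en-1-yl]-5-[(3Z)-5-(TBDPS-oxy)-3-methylpent-3-en-1-yl]-6-(3-hydroxypropyl)-6-methyl-1,4-dioxan-2-one
Conditions: HF·pyridine, pyridine, THF, 0 °C
Reagents that add atoms: none
Why: Buffered fluoride desilylation removes the primary TBS ether selectively and leaves the two TBDPS ethers and the lactone untouched.

Step 18
Reactants: 24 primary alcohol
Product: 26 3-[(2R,3S,5RS)-5-[(3Z)-5-(TBDPS-oxy)-4-methylpent-3-en-1-yl]-3-[(3Z)-5-(TBDPS-oxy)-3-methylpent-3-en-1-yl]-2-methyl-6-oxo-1,4-dioxan-2-yl]propanoic acid, via aldehyde 25 (not isolated)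
Conditions: TEMPO (0.2 equiv), PhI(OAc)2 (2.5 equiv), MeCN/H2O 1:1, rt
Reagents that add atoms: water, O
Why: TEMPO/oxoammonium oxidation takes the alcohol through the aldehyde hydrate to the acid without affecting the trisubstituted alkenes.

Step 19
Reactants: 26 carboxylic acid
Product: 27 3-[(2R,3S,5RS)-5-[(3Z)-5-(TBDPS-oxy)-4-methylpent-3-en-1-yl]-3-[(3Z)-5-(TBDPS-oxy)-3-methylpent-3-en-1-yl]-2-methyl-6-oxo-1,4-dioxan-2-yl]-N-methoxy-N-methylpropanamide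
Conditions: MeNHOMe·HCl, EDCI·HCl, HOBt, i-Pr2NEt, CH2Cl2, 0 °C → rt
Reagents that add atoms: N,O-dimethylhydroxylamine hydrochloride, CNOC.Cl
Why: Carbodiimide amide coupling gives the Weinreb amide, an acyl acceptor whose α‑protons are too weakly acidic for LiHMDS and which stops at the tetrahedral stage.

Step 20
Reactants: 27 Weinreb amide
Product: 29 (1R,5R,9S)-1-[(3Z)-5-(TBDPS-oxy)-4-methylpent-3-en-1-yl]-9-[(3Z)-5-(TBDPS-oxy)-3-methylpent-3-en-1-yl]-5-methyl-6,8-dioxabicyclo[3.2.2]nonane-2,7-dione, via lithium hemiaminal adduct 28 (not isolated)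
Conditions: LiHMDS (1.3 equiv), THF (0.005 M), –78 → –10 °C; sat. aq NH4Cl
Reagents that add atoms: none
Why: Intramolecular Claisen‑type (Dieckmann‑like) C‑acylation of the lactone enolate by the tethered Weinreb amide can only occur on the enolate face carrying the tether, so the quaternary bridgehead C1 (R) is dictated by C5, and the chelated adduct prevents retro‑Claisen until quench.

Step 21
Reactants: 29 bis‑TBDPS dione
Product: 30 (1R,5R,9S)-1-[(3Z)-5-hydroxy-4-methylpent-3-en-1-yl]-9-[(3Z)-5-hydroxy-3-methylpent-3-en-1-yl]-5-methyl-6,8-dioxabicyclo[3.2.2]nonane-2,7-dione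
Conditions: HF·pyridine (excess), THF, 0 °C → rt
Reagents that add atoms: none
Why: Acidic fluoride desilylation frees both allylic alcohols without exposing the β‑keto lactone to base, and gives a polar substrate suited to an aqueous biotransformation.

Step 22
Reactants: 30 keto diol
Product: 31 (1R,2S,5R,9S)-2-hydroxy-1-[(3Z)-5-hydroxy-4-methylpent-3-en-1-yl]-9-[(3Z)-5-hydroxy-3-methylpent-3-en-1-yl]-5-methyl-6,8-dioxabicyclo[3.2.2]nonan-7-one (CNP0105745.1)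
Conditions: (S)-selective ketoreductase (KRED, chosen from a screening panel), NADP+ (cat.), i-PrOH (10% v/v), phosphate buffer pH 7.0, DMSO (5%), 30 °C
Reagents that add atoms: none
Why: Ketoreductase‑catalysed carbonyl reduction transfers hydride from NADPH to the ketone face on the ether‑bridge side, setting C2 as S under enzyme control at neutral pH, with isopropanol recycling the cofactor.

## Compound list

1 | nerol, (2Z)-3,7-dimethylocta-2,6-dien-1-ol | CC(C)=CCC/C(C)=C\CO | starting material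
2 | tert-butyl{[(2Z)-3,7-dimethylocta-2,6-dien-1-yl]oxy}diphenylsilane | CC(C)=CCC/C(C)=C\CO[Si](c1ccccc1)(c1ccccc1)C(C)(C)C | intermediate
3 | (2E,6Z)-8-(TBDPS-oxy)-2,6-dimethylocta-2,6-dien-1-ol | OC/C(C)=C/CC/C(C)=C\CO[Si](c1ccccc1)(c1ccccc1)C(C)(C)C | intermediate
4 | [(2S,3S)-3-[(3Z)-5-(TBDPS-oxy)-3-methylpent-3-en-1-yl]-2-methyloxiran-2-yl]methanol | OC[C@]1(C)O[C@H]1CC/C(C)=C\CO[Si](c1ccccc1)(c1ccccc1)C(C)(C)C | intermediate
5 | (2R,3S)-3-[(3Z)-5-(TBDPS-oxy)-3-methylpent-3-en-1-yl]-2-methyloxirane-2-carbaldehyde | O=C[C@]1(C)O[C@H]1CC/C(C)=C\CO[Si](c1ccccc1)(c1ccccc1)C(C)(C)C | intermediate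
6 | methyl (triphenyl-λ5-phosphanylidene)acetate | COC(=O)C=P(c1ccccc1)(c1ccccc1)c1ccccc1 | starting material
7 | methyl (2E)-3-[(2S,3S)-3-[(3Z)-5-(TBDPS-oxy)-3-methylpent-3-en-1-yl]-2-methyloxiran-2-yl]prop-2-enoate | COC(=O)/C=C/[C@]1(C)O[C@H]1CC/C(C)=C\CO[Si](c1ccccc1)(c1ccccc1)C(C)(C)C | intermediate
8 | methyl 3-[(2S,3S)-3-[(3Z)-5-(TBDPS-oxy)-3-methylpent-3-en-1-yl]-2-methyloxiran-2-yl]propanoate | COC(=O)CC[C@]1(C)O[C@H]1CC/C(C)=C\CO[Si](c1ccccc1)(c1ccccc1)C(C)(C)C | intermediate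
9 | 3-[(2S,3S)-3-[(3Z)-5-(TBDPS-oxy)-3-methylpent-3-en-1-yl]-2-methyloxiran-2-yl]propanoic acid | OC(=O)CC[C@]1(C)O[C@H]1CC/C(C)=C\CO[Si](c1ccccc1)(c1ccccc1)C(C)(C)C | intermediate
10 | (5R)-5-[(1S,4Z)-6-(TBDPS-oxy)-1-hydroxy-4-methylhex-4-en-1-yl]-5-methyloxolan-2-one | O=C1CC[C@@](C)(O1)[C@@H](O)CC/C(C)=C\CO[Si](c1ccccc1)(c1ccccc1)C(C)(C)C | intermediate
11 | (4R,5S,8Z)-10-(TBDPS-oxy)-4,8-dimethyldec-8-ene-1,4,5-triol | OCCC[C@@](C)(O)[C@@H](O)CC/C(C)=C\CO[Si](c1ccccc1)(c1ccccc1)C(C)(C)C | intermediate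
12 | (4R,5S,8Z)-1-(TBS-oxy)-10-(TBDPS-oxy)-4,8-dimethyldec-8-ene-4,5-diol | CC(C)(C)[Si](C)(C)OCCC[C@@](C)(O)[C@@H](O)CC/C(C)=C\CO[Si](c1ccccc1)(c1ccccc1)C(C)(C)C | intermediate
13 | bromoacetic acid | OC(=O)CBr | starting material
14 | {[(2Z,6S,7R)-10-(TBS-oxy)-1-(TBDPS-oxy)-7-hydroxy-3,7-dimethyldec-2-en-6-yl]oxy}acetic acid | OC(=O)CO[C@@H](CC/C(C)=C\CO[Si](c1ccccc1)(c1ccccc1)C(C)(C)C)[C@](C)(O)CCCO[Si](C)(C)C(C)(C)C | intermediate
15 | (5S,6R)-6-[3-(TBS-oxy)propyl]-5-[(3Z)-5-(TBDPS-oxy)-3-methylpent-3-en-1-yl]-6-methyl-1,4-dioxan-2-one | O=C1CO[C@@H](CC/C(C)=C\CO[Si](c2ccccc2)(c2ccccc2)C(C)(C)C)[C@@](C)(CCCO[Si](C)(C)C(C)(C)C)O1 | intermediate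
16 | 3-(TBS-oxy)propanal | O=CCCO[Si](C)(C)C(C)(C)C | starting material
17 | methyl 2-[bis(2,2,2-trifluoroethoxy)phosphoryl]propanoate | COC(=O)C(C)P(=O)(OCC(F)(F)F)OCC(F)(F)F | starting material
18 | methyl (2Z)-5-(TBS-oxy)-2-methylpent-2-enoate | C/C(=C/CCO[Si](C)(C)C(C)(C)C)C(=O)OC | intermediate
19 | (2Z)-5-(TBS-oxy)-2-methylpent-2-en-1-ol | C/C(=C/CCO[Si](C)(C)C(C)(C)C)CO | intermediate
20 | (2Z)-1-(TBDPS-oxy)-5-(TBS-oxy)-2-methylpent-2-ene | C/C(=C/CCO[Si](C)(C)C(C)(C)C)CO[Si](c1ccccc1)(c1ccccc1)C(C)(C)C | intermediate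
21 | (3Z)-5-(TBDPS-oxy)-4-methylpent-3-en-1-ol | C/C(=C/CCO)CO[Si](c1ccccc1)(c1ccccc1)C(C)(C)C | intermediate
22 | tert-butyl{[(2Z)-5-iodo-2-methylpent-2-en-1-yl]oxy}diphenylsilane | C/C(=C/CCI)CO[Si](c1ccccc1)(c1ccccc1)C(C)(C)C | intermediate
23 | (3RS,5S,6R)-3-[(3Z)-5-(TBDPS-oxy)-4-methylpent-3-en-1-yl]-5-[(3Z)-5-(TBDPS-oxy)-3-methylpent-3-en-1-yl]-6-[3-(TBS-oxy)propyl]-6-methyl-1,4-dioxan-2-one | C/C(=C/CCC1O[C@@H](CC/C(C)=C\CO[Si](c2ccccc2)(c2ccccc2)C(C)(C)C)[C@@](C)(CCCO[Si](C)(C)C(C)(C)C)OC1=O)CO[Si](c1ccccc1)(c1ccccc1)C(C)(C)C | intermediate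
24 | (3RS,5S,6R)-3-[(3Z)-5-(TBDPS-oxy)-4-methylpent-3-en-1-yl]-5-[(3Z)-5-(TBDPS-oxy)-3-methylpent-3-en-1-yl]-6-(3-hydroxypropyl)-6-methyl-1,4-dioxan-2-one | C/C(=C/CCC1O[C@@H](CC/C(C)=C\CO[Si](c2ccccc2)(c2ccccc2)C(C)(C)C)[C@@](C)(CCCO)OC1=O)CO[Si](c1ccccc1)(c1ccccc1)C(C)(C)C | intermediate
25 | 3-[(2R,3S,5RS)-5-[(3Z)-5-(TBDPS-oxy)-4-methylpent-3-en-1-yl]-3-[(3Z)-5-(TBDPS-oxy)-3-methylpent-3-en-1-yl]-2-methyl-6-oxo-1,4-dioxan-2-yl]propanal | C/C(=C/CCC1O[C@@H](CC/C(C)=C\CO[Si](c2ccccc2)(c2ccccc2)C(C)(C)C)[C@@](C)(CCC=O)OC1=O)CO[Si](c1ccccc1)(c1ccccc1)C(C)(C)C | intermediate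
26 | 3-[(2R,3S,5RS)-5-[(3Z)-5-(TBDPS-oxy)-4-methylpent-3-en-1-yl]-3-[(3Z)-5-(TBDPS-oxy)-3-methylpent-3-en-1-yl]-2-methyl-6-oxo-1,4-dioxan-2-yl]propanoic acid | C/C(=C/CCC1O[C@@H](CC/C(C)=C\CO[Si](c2ccccc2)(c2ccccc2)C(C)(C)C)[C@@](C)(CCC(=O)O)OC1=O)CO[Si](c1ccccc1)(c1ccccc1)C(C)(C)C | intermediate
27 | 3-[(2R,3S,5RS)-5-[(3Z)-5-(TBDPS-oxy)-4-methylpent-3-en-1-yl]-3-[(3Z)-5-(TBDPS-oxy)-3-methylpent-3-en-1-yl]-2-methyl-6-oxo-1,4-dioxan-2-yl]-N-methoxy-N-methylpropanamide | C/C(=C/CCC1O[C@@H](CC/C(C)=C\CO[Si](c2ccccc2)(c2ccccc2)C(C)(C)C)[C@@](C)(CCC(=O)N(C)OC)OC1=O)CO[Si](c1ccccc1)(c1ccccc1)C(C)(C)C | intermediate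
28 | lithium (1R,5R,9S)-2-[methoxy(methyl)amino]-1-[(3Z)-5-(TBDPS-oxy)-4-methylpent-3-en-1-yl]-9-[(3Z)-5-(TBDPS-oxy)-3-methylpent-3-en-1-yl]-5-methyl-7-oxo-6,8-dioxabicyclo[3.2.2]nonan-2-olate (C2 undefined) | C/C(=C/CC[C@@]12O[C@@H](CC/C(C)=C\CO[Si](c3ccccc3)(c3ccccc3)C(C)(C)C)[C@@](C)(CCC1(O[Li])N(C)OC)OC2=O)CO[Si](c1ccccc1)(c1ccccc1)C(C)(C)C | intermediate
29 | (1R,5R,9S)-1-[(3Z)-5-(TBDPS-oxy)-4-methylpent-3-en-1-yl]-9-[(3Z)-5-(TBDPS-oxy)-3-methylpent-3-en-1-yl]-5-methyl-6,8-dioxabicyclo[3.2.2]nonane-2,7-dione | C/C(=C/CC[C@@]12O[C@@H](CC/C(C)=C\CO[Si](c3ccccc3)(c3ccccc3)C(C)(C)C)[C@@](C)(CCC1=O)OC2=O)CO[Si](c1ccccc1)(c1ccccc1)C(C)(C)C | intermediate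
30 | (1R,5R,9S)-1-[(3Z)-5-hydroxy-4-methylpent-3-en-1-yl]-9-[(3Z)-5-hydroxy-3-methylpent-3-en-1-yl]-5-methyl-6,8-dioxabicyclo[3.2.2]nonane-2,7-dione | C/C(=C/CC[C@@]12O[C@@H](CC/C(C)=C\CO)[C@@](C)(CCC1=O)OC2=O)CO | intermediate
31 | (1R,2S,5R,9S)-2-hydroxy-1-[(3Z)-5-hydroxy-4-methylpent-3-en-1-yl]-9-[(3Z)-5-hydroxy-3-methylpent-3-en-1-yl]-5-methyl-6,8-dioxabicyclo[3.2.2]nonan-7-one | C/C(=C/CC[C@@]12O[C@@H](CC/C(C)=C\CO)[C@@](C)(CC[C@@H]1O)OC2=O)CO | target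

## Step count and risks

Total steps: 22. Longest linear sequence: 17 (steps 1–10, then 16–22); the iodide branch (steps 11–15) is 5 steps.

Three steps most likely to fail:

1. Step 20 (bridging C‑acylation). The hindered, fully substituted enolate must reach the amide through a boat‑like dioxanone, and intermolecular Claisen condensation or amide α‑deprotonation may compete. The fallback sets out from 23 and comes back at 29. The enolate of 23 (LiHMDS, –78 °C) is trapped with PhSeBr to give the α‑phenylselanyl lactone F1. HF·pyridine gives the primary alcohol F2, and Dess–Martin periodinane gives the aldehyde F3. SmI2 (THF, –78 °C) then cleaves the C–Se bond to a samarium enolate, which closes onto the aldehyde in a Reformatsky‑type aldol to give the bridged β‑hydroxy lactone F4 as C2 epimers. Dess–Martin oxidation of F4 returns ketone 29.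

2. Step 16 (enolate alkylation with an unactivated homoallylic iodide). E2 elimination to the diene or low conversion is possible. The fallback sets out from 12 and comes back at 23. Rh2(OAc)4‑catalysed O–H insertion of dimethyl diazomalonate into the secondary hydroxyl of 12 gives the alkoxymalonate F5. DBU‑catalysed lactonisation closes the 3‑methoxycarbonyl dioxanone F6. Its soft, malonate‑type anion (Cs2CO3, DMF) is alkylated by 22 to give the quaternary ester F7. Krapcho demethoxycarbonylation (LiCl, wet DMSO, 130 °C) then delivers 23.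

3. Step 22 (ketoreductase). No panel enzyme may accept the hindered bridged ketone, or the selectivity may be for the C2 epimer. The fallback sets out from 29 and comes back at 31. Catalyst‑controlled CBS reduction of 29 ((R)-Me-CBS oxazaborolidine, catecholborane, toluene, –78 °C; quaternary C1 as the large group) gives the silylated (2S)-alcohol F8. HF·pyridine then removes both TBDPS groups to give 31.

Further compounds
F1 | step 20 | (3RS,5S,6R)-3-[(3Z)-5-(TBDPS-oxy)-4-methylpent-3-en-1-yl]-5-[(3Z)-5-(TBDPS-oxy)-3-methylpent-3-en-1-yl]-6-[3-(TBS-oxy)propyl]-6-methyl-3-(phenylselanyl)-1,4-dioxan-2-one | C/C(=C/CCC1([Se]c2ccccc2)O[C@@H](CC/C(C)=C\CO[Si](c2ccccc2)(c2ccccc2)C(C)(C)C)[C@@](C)(CCCO[Si](C)(C)C(C)(C)C)OC1=O)CO[Si](c1ccccc1)(c1ccccc1)C(C)(C)C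
F2 | step 20 | (3RS,5S,6R)-3-[(3Z)-5-(TBDPS-oxy)-4-methylpent-3-en-1-yl]-5-[(3Z)-5-(TBDPS-oxy)-3-methylpent-3-en-1-yl]-6-(3-hydroxypropyl)-6-methyl-3-(phenylselanyl)-1,4-dioxan-2-one | C/C(=C/CCC1([Se]c2ccccc2)O[C@@H](CC/C(C)=C\CO[Si](c2ccccc2)(c2ccccc2)C(C)(C)C)[C@@](C)(CCCO)OC1=O)CO[Si](c1ccccc1)(c1ccccc1)C(C)(C)C
F3 | step 20 | 3-[(2R,3S,5RS)-5-[(3Z)-5-(TBDPS-oxy)-4-methylpent-3-en-1-yl]-3-[(3Z)-5-(TBDPS-oxy)-3-methylpent-3-en-1-yl]-2-methyl-6-oxo-5-(phenylselanyl)-1,4-dioxan-2-yl]propanal | C/C(=C/CCC1([Se]c2ccccc2)O[C@@H](CC/C(C)=C\CO[Si](c2ccccc2)(c2ccccc2)C(C)(C)C)[C@@](C)(CCC=O)OC1=O)CO[Si](c1ccccc1)(c1ccccc1)C(C)(C)C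
F4 | step 20 | (1R,2RS,5R,9S)-2-hydroxy-1-[(3Z)-5-(TBDPS-oxy)-4-methylpent-3-en-1-yl]-9-[(3Z)-5-(TBDPS-oxy)-3-methylpent-3-en-1-yl]-5-methyl-6,8-dioxabicyclo[3.2.2]nonan-7-one | C/C(=C/CC[C@@]12O[C@@H](CC/C(C)=C\CO[Si](c3ccccc3)(c3ccccc3)C(C)(C)C)[C@@](C)(CCC1O)OC2=O)CO[Si](c1ccccc1)(c1ccccc1)C(C)(C)C
F5 | step 16 | dimethyl 2-{[(2Z,6S,7R)-10-(TBS-oxy)-1-(TBDPS-oxy)-7-hydroxy-3,7-dimethyldec-2-en-6-yl]oxy}propanedioate | COC(=O)C(O[C@@H](CC/C(C)=C\CO[Si](c1ccccc1)(c1ccccc1)C(C)(C)C)[C@](C)(O)CCCO[Si](C)(C)C(C)(C)C)C(=O)OC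
F6 | step 16 | methyl (2RS,5R,6S)-5-[3-(TBS-oxy)propyl]-6-[(3Z)-5-(TBDPS-oxy)-3-methylpent-3-en-1-yl]-5-methyl-3-oxo-1,4-dioxane-2-carboxylate | COC(=O)C1O[C@@H](CC/C(C)=C\CO[Si](c2ccccc2)(c2ccccc2)C(C)(C)C)[C@@](C)(CCCO[Si](C)(C)C(C)(C)C)OC1=O
F7 | step 16 | methyl (2RS,5R,6S)-2-[(3Z)-5-(TBDPS-oxy)-4-methylpent-3-en-1-yl]-5-[3-(TBS-oxy)propyl]-6-[(3Z)-5-(TBDPS-oxy)-3-methylpent-3-en-1-yl]-5-methyl-3-oxo-1,4-dioxane-2-carboxylate | C/C(=C/CCC1(C(=O)OC)O[C@@H](CC/C(C)=C\CO[Si](c2ccccc2)(c2ccccc2)C(C)(C)C)[C@@](C)(CCCO[Si](C)(C)C(C)(C)C)OC1=O)CO[Si](c1ccccc1)(c1ccccc1)C(C)(C)C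
F8 | step 22 | (1R,2S,5R,9S)-2-hydroxy-1-[(3Z)-5-(TBDPS-oxy)-4-methylpent-3-en-1-yl]-9-[(3Z)-5-(TBDPS-oxy)-3-methylpent-3-en-1-yl]-5-methyl-6,8-dioxabicyclo[3.2.2]nonan-7-one | C/C(=C/CC[C@@]12O[C@@H](CC/C(C)=C\CO[Si](c3ccccc3)(c3ccccc3)C(C)(C)C)[C@@](C)(CC[C@@H]1O)OC2=O)CO[Si](c1ccccc1)(c1ccccc1)C(C)(C)C
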